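Time drops out when you divide the rate of a path that spends two L on each E by the rate of the path that spends one L to make D. E cancels as well, so that quotient of forward rates grows in proportion to L. Amounts need not follow the quotient, and in the runs D fades later, so I use it as an assumption for the ratio of missing E (neither E nor D) to D at the D peak, with L taken as charged.

| flask | E | L | remark | time |
|---|---|---|---|---|
| violet | 0.050 M | 0.027 M | run made earlier |  |
| grey | 0.050 M | 0.060 M | run made earlier |  |
| amber | 0.10 M | 0.040 M | run made earlier |  |
| flask | 0.050 M | 0.0400 M |  | 8.0 h |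

| run | time / h | D / % | E / % |
|---|---|---|---|
| violet | 0.0833 | 16 | 81 |
| violet | 0.250 | 16 | 71 |
| violet | 0.833 | 17 | 69 |
| violet | 2.50 | 6 | 76 |
| violet | 8.00 | 2 | 70 |
| grey | 0.0833 | 23 | 60 |
| grey | 0.250 | 25 | 46 |
| grey | 0.833 | 18 | 40 |
| grey | 2.50 | 5 | 43 |
| grey | 8.00 | 2 | 44 |
| amber | 0.0833 | 17 | 81 |
| amber | 0.250 | 17 | 76 |
| amber | 0.833 | 12 | 76 |
| amber | 2.50 | 8 | 80 |
| amber | 8.00 | 1 | 79 |

(each reading ± 2 percentage points)

1. the moment within 8.0 h at which there is most D
2. the amount of D, in percent of the E charged, at that time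



In the grey run, D has its highest reading at 0.250 h, with E at 46 % and D at 25 %. From that reading, with its scatter, I take the split factor S, a selectivity factor: missing E per D per molar of L charged 19.3 M⁻¹.

The flask has two extremes. If each L made one D, D would reach 80.0 % of the E charged. If L went two to each E and no D stayed, D would be nil and E would stop after losing 40.0 %. The real flask lies between them: grey E already stands at 46 % at its D peak against 44 % at 8.00 h, so I let the flask's peak come with nearly that loss, split by S. That gives me 22.6 % of D, near the grey peak time.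

The forecast, “Interpolating the plateaus”, gave 20 % (17 % to 24 %) at 0.25 h (0.1 h to 0.6 h).

The flask gave 22.7 % at 0.242 h.

    E + 2 L → J (k = 1700 M⁻² h⁻¹)
    E + L ⇌ D (K = 28.0 M⁻¹, k = 110 M⁻¹ h⁻¹)
    L + D → Z (k = 6.90 M⁻¹ h⁻¹)

Up to 0.242 h the flask ran E + L to D and E + 2 L to J together, leaving E at 62.0 %, D at 22.7 % and J at 14.7 %, a J to D ratio of 0.648 against 0.773 from S. After that, by 8.00 h, E stood at 60.2 %, L had fallen to 4.64 % of its charge, D had fallen to 3.22 % and J had risen to 33.6 %. With 0.016 M of L, S gives 12.2 %, and that flask's best was 12.9 %.

(The runs are simulated with constants of no real substance; scatter was added.)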